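The depsidone is opened at the lactone C–O and the diaryl ether C–O bond. This gives ring A salicylate 14 and ring B bromide 19, and the plan rests on building pentasubstituted ring A. Without its C-methyl and its ester carbonyl carbon, ring A is a mirror-symmetric benzaldehyde with oxygen on both ortho carbons. These two carbons sit on adjacent ring atoms next to the ether-bearing C–O. The key step exploits this. A 3-methoxyaryne from the 4-chloro-2,6-dimethoxybenzaldehyde acetal 5 takes up methyllithium and then CO2, forging both C–C bonds in one flask, and the neighbouring methoxy group fixes their order. Ring B derives from methyl 2,4-dihydroxy-3,6-dimethylbenzoate. The labile lactol carbon is resolved last.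

Key step: step 3

Assumption: the hydroxyphthalide carbon C-1 epimerises through the ring-opened formyl acid. Its (S) configuration is therefore fixed in the last operation, and 24 is handled cold in acidic aprotic media and stored as a solid.
Remark: ring A is the methyl-bearing arene; ring B is the arene fused to the lactol.

Step 1
Reactants: 1 1-chloro-3,5-dimethoxybenzene; 2 N,N-dimethylformamide
Product: 4 4-chloro-2,6-dimethoxybenzaldehyde, via 4-chloro-2,6-dimethoxyphenyllithium 3 (not isolated)
Conditions: n-BuLi (1.1 equiv), THF, −78 to −30 °C; DMF, −78 °C to rt; 1 M HCl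
Reagents that add atoms: N,N-dimethylformamide CN(C)C=O
Why: Directed ortho-metalation by an alkyllithium favours the hydrogen flanked by both coordinating methoxy groups over those next to chlorine, the low temperature prevents LiCl loss from any minor regioisomer, and the aryllithium is formylated in a Bouveault-type reaction.

Step 2
Reactants: 4 4-chloro-2,6-dimethoxybenzaldehyde
Product: 5 4-chloro-2,6-dimethoxybenzaldehyde dimethyl acetal
Conditions: HC(OMe)3 (3 equiv), MeOH, p-TsOH (cat.), 50 °C; Et3N quench
Reagents that add atoms: trimethyl orthoformate COC(OC)OC; methanol CO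
Why: Acid-catalysed acetalisation is driven to completion by the orthoformate as water scavenger, and the basic quench preserves the acid-labile but organolithium-proof dimethyl acetal.

Step 3
Reactants: 5 4-chloro-2,6-dimethoxybenzaldehyde dimethyl acetal; 6 methyllithium; 7 carbon dioxide
Product: 12 3-formyl-2,4-dimethoxy-6-methylbenzoic acid, via lithiated chloroarene 8 (not isolated), via 3-methoxyaryne 9 (not isolated), via ortho-methoxy aryllithium 10 (not isolated), via acetal acid 11 (not isolated)
Conditions: s-BuLi (1.05 equiv), THF, −78 °C, 1 h; MeLi (3.5 equiv), −78 to −10 °C; transfer into CO2(s)/THF, −78 °C to rt; 1 M HCl, THF, rt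
Reagents that add atoms: methyllithium [Li]C; carbon dioxide O=C=O; water O
Why: s-BuLi removes one of the two ring hydrogens of 5, each flanked by chlorine and methoxy, and complete metalation at −78 °C before any aryne exists keeps unreacted 5 from later protonating the product anion. On warming, 8 loses LiCl to give aryne 9, the excess MeLi adds to the aryne carbon remote from the methoxy group, and aryllithium 10 is carboxylated by inverse addition to CO2, so the aryl–CH3 and aryl–CO2H bonds form on neighbouring carbons. The closest known reaction type is the three-component aryne coupling of meta-haloanisoles (deprotonative aryne generation, carbometalation, CO2 quench) used to make resorcylates. No ring is closed and no stereocentre is created. The selectivity needed is the regiochemistry of methyl addition; the methoxy group beside the triple bond secures it by polarising and distorting the aryne so that charge builds up on the adjacent carbon, where induction and O–Li coordination stabilise it, and the mirror symmetry of 5 means that either hydrogen leads to the same aryne. The acidic work-up releases acid 11 and deliberately hydrolyses its very labile electron-rich acetal, which is no longer needed, to aldehyde 12.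

Step 4
Reactants: 12 3-formyl-2,4-dimethoxy-6-methylbenzoic acid
Product: 13 3-formyl-2-hydroxy-4-methoxy-6-methylbenzoic acid
Conditions: BCl3 (1.3 equiv), CH2Cl2, −78 to −10 °C; H2O
Reagents that add atoms: none
Why: In this chelation-directed BCl3 ether cleavage boron is anchored on the carboxyl group and closes a six-membered chelate onto the adjacent methoxy oxygen, which is twisted out of conjugation between two carbonyl groups and is dealkylated first, while the limiting charge of reagent spares the planar 4-methoxy group.

Step 5
Reactants: 13 3-formyl-2-hydroxy-4-methoxy-6-methylbenzoic acid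
Product: 14 benzyl 3-formyl-2-hydroxy-4-methoxy-6-methylbenzoate
Conditions: BnBr (1.05 equiv), KHCO3 (1.2 equiv), DMF, rt
Reagents that add atoms: benzyl bromide BrCc1ccccc1
Why: SN2 alkylation of the carboxylate formed by the weak base should be much faster than alkylation of the hindered, hydrogen-bonded phenol, so only the ester is expected.

Step 6
Reactants: 15 methyl 2,4-dihydroxy-3,6-dimethylbenzoate
Product: 16 methyl 3-bromo-4,6-dihydroxy-2,5-dimethylbenzoate
Conditions: Br2 (1.05 equiv), AcOH, rt
Reagents that add atoms: bromine BrBr
Why: Electrophilic aromatic bromination can enter only the single free ring position, which is ortho to one hydroxyl group and para to the other.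

Step 7
Reactants: 16 methyl 3-bromo-4,6-dihydroxy-2,5-dimethylbenzoate
Product: 17 methyl 3-bromo-4,6-dimethoxy-2,5-dimethylbenzoate
Conditions: MeI (4 equiv), K2CO3 (4 equiv), DMF, 60 °C
Reagents that add atoms: iodomethane CI
Why: Williamson etherification caps both phenols as methyl ethers that tolerate radical bromination, silver salts and the basic coupling, warm DMF overcoming the hydrogen bond of the hydroxyl next to the ester.

Step 8
Reactants: 17 methyl 3-bromo-4,6-dimethoxy-2,5-dimethylbenzoate
Product: 18 methyl 3-bromo-2,5-bis(dibromomethyl)-4,6-dimethoxybenzoate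
Conditions: NBS (4.6 equiv), AIBN (cat.), PhCF3, 85 °C, visible light
Reagents that add atoms: N-bromosuccinimide O=C1CCC(=O)N1Br
Why: In this Wohl–Ziegler bromination every ring position is occupied, so only the two benzylic methyl groups can react, and excess reagent carries each to the dibromomethyl stage, where steric and polar deactivation stops further bromination.

Step 9
Reactants: 18 methyl 3-bromo-2,5-bis(dibromomethyl)-4,6-dimethoxybenzoate
Product: 19 methyl 3-bromo-2,5-diformyl-4,6-dimethoxybenzoate
Conditions: AgNO3 (4.5 equiv), acetone/H2O (4:1), rt, dark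
Reagents that add atoms: water O
Why: Silver-assisted hydrolysis of benzylic gem-dibromides delivers aldehydes at room temperature, a method that normally leaves a methyl ester next to the new formyl group in place.

Step 10
Reactants: 14 benzyl 3-formyl-2-hydroxy-4-methoxy-6-methylbenzoate; 19 methyl 3-bromo-2,5-diformyl-4,6-dimethoxybenzoate
Product: 20 benzyl 2-[2,5-diformyl-4,6-dimethoxy-3-(methoxycarbonyl)phenoxy]-3-formyl-4-methoxy-6-methylbenzoate
Conditions: CuI (0.5 equiv), picolinic acid (1 equiv), K3PO4 (2 equiv), 4 Å MS, DMSO, 90 °C, Ar
Reagents that add atoms: none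
Why: In this ligand-accelerated Ullmann diaryl ether synthesis the C–Br bond of 19 is activated toward monovalent copper by the ortho formyl group and two further acceptors, attack at the methoxy-bearing carbons is unproductive because the aryloxide is expelled in preference to methoxide, and none of the aldehydes is enolisable.

Step 11
Reactants: 20 the diaryl ether of step 10
Product: 21 2-[2,5-diformyl-4,6-dihydroxy-3-(methoxycarbonyl)phenoxy]-3-formyl-4-hydroxy-6-methylbenzoic acid
Conditions: BCl3 (10 equiv), CH2Cl2, −78 to 0 °C; H2O
Reagents that add atoms: none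
Why: Each of the three aryl methyl ethers lies ortho to a carbonyl oxygen that anchors boron (chelation-directed BCl3 dealkylation) and the benzyl ester is cleaved by the same reagent, whereas the methyl ester, the diaryl ether and the aldehydes should persist at or below 0 °C.

Step 12
Reactants: 21 the seco acid of step 11
Product: 22 methyl 4,6,9-triformyl-3,8-dihydroxy-1-methyl-11-oxo-11H-dibenzo[b,e][1,4]dioxepine-7-carboxylate
Conditions: (CF3CO)2O (4 equiv), toluene/CH2Cl2 (0.005 M), 0 °C to rt; H2O/THF
Reagents that add atoms: none
Why: In this anhydride-mediated depsidone lactonisation only the ring B hydroxyl ortho to the ether bridge can reach the activated ring A acyl carbon (seven-membered ring), the ring B carboxyl is still masked as its methyl ester, and transient trifluoroacetates on the other phenols fall off in the aqueous work-up.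

Step 13
Reactants: 22 the depsidone methyl ester of step 12
Product: 23 racemic 1,4,10-trihydroxy-8-methyl-3,7-dioxo-1,3-dihydro-7H-isobenzofuro[4,5-b][1,4]benzodioxepine-5,11-dicarbaldehyde
Conditions: 2 M HCl/1,4-dioxane (1:2), 60 °C
Reagents that add atoms: water O
Why: The hydrated formyl group next to the ester attacks the ester carbonyl and expels methanol (neighbouring-group-assisted hydrolysis, ring–chain tautomerism of a 2-formylbenzoate) to give the five-membered hydroxyphthalide as the racemate, while the di-ortho-substituted depsidone ester is shielded from acid-catalysed acyl–oxygen cleavage.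

Step 14
Reactants: 23 the racemic lactol
Product: 24 (1S)-1,4,10-trihydroxy-8-methyl-3,7-dioxo-1,3-dihydro-7H-isobenzofuro[4,5-b][1,4]benzodioxepine-5,11-dicarbaldehyde
Conditions: preparative HPLC, amylose tris(3,5-dimethylphenylcarbamate) immobilised on silica, n-heptane/THF, 0.1% TFA, 5 °C; cold evaporation
Reagents that add atoms: none
Why: Chromatographic resolution on a polysaccharide carbamate phase separates the two lactol enantiomers, the cold acidic aprotic eluent holds back ring opening to the formyl carboxylate that would racemise C-1, and the (S) fraction is to be identified by ECD against calculation.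

Compound list
1 | 1-chloro-3,5-dimethoxybenzene | COc1cc(Cl)cc(OC)c1 | starting material
2 | N,N-dimethylformamide | CN(C)C=O | starting material
3 | 4-chloro-2,6-dimethoxyphenyllithium | [Li]c1c(OC)cc(Cl)cc1OC | intermediate
4 | 4-chloro-2,6-dimethoxybenzaldehyde | COc1cc(Cl)cc(OC)c1C=O | intermediate
5 | 4-chloro-2,6-dimethoxybenzaldehyde dimethyl acetal | COC(OC)c1c(OC)cc(Cl)cc1OC | intermediate
6 | methyllithium | [Li]C | starting material
7 | carbon dioxide | O=C=O | starting material
8 | 6-chloro-3-(dimethoxymethyl)-2,4-dimethoxyphenyllithium | [Li]c1c(Cl)cc(OC)c(C(OC)OC)c1OC | intermediate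
9 | 4-(dimethoxymethyl)-3,5-dimethoxybenzyne | COC(OC)C1=C(OC)C#CC=C1OC | intermediate
10 | 3-(dimethoxymethyl)-2,4-dimethoxy-6-methylphenyllithium | [Li]c1c(C)cc(OC)c(C(OC)OC)c1OC | intermediate
11 | 3-(dimethoxymethyl)-2,4-dimethoxy-6-methylbenzoic acid | COC(OC)c1c(OC)cc(C)c(C(=O)O)c1OC | intermediate
12 | 3-formyl-2,4-dimethoxy-6-methylbenzoic acid | Cc1cc(OC)c(C=O)c(OC)c1C(=O)O | intermediate
13 | 3-formyl-2-hydroxy-4-methoxy-6-methylbenzoic acid | Cc1cc(OC)c(C=O)c(O)c1C(=O)O | intermediate
14 | benzyl 3-formyl-2-hydroxy-4-methoxy-6-methylbenzoate | Cc1cc(OC)c(C=O)c(O)c1C(=O)OCc1ccccc1 | intermediate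
15 | methyl 2,4-dihydroxy-3,6-dimethylbenzoate | COC(=O)c1c(C)cc(O)c(C)c1O | starting material
16 | methyl 3-bromo-4,6-dihydroxy-2,5-dimethylbenzoate | COC(=O)c1c(C)c(Br)c(O)c(C)c1O | intermediate
17 | methyl 3-bromo-4,6-dimethoxy-2,5-dimethylbenzoate | COC(=O)c1c(C)c(Br)c(OC)c(C)c1OC | intermediate
18 | methyl 3-bromo-2,5-bis(dibromomethyl)-4,6-dimethoxybenzoate | COC(=O)c1c(C(Br)Br)c(Br)c(OC)c(C(Br)Br)c1OC | intermediate
19 | methyl 3-bromo-2,5-diformyl-4,6-dimethoxybenzoate | COC(=O)c1c(C=O)c(Br)c(OC)c(C=O)c1OC | intermediate
20 | benzyl 2-[2,5-diformyl-4,6-dimethoxy-3-(methoxycarbonyl)phenoxy]-3-formyl-4-methoxy-6-methylbenzoate | Cc1cc(OC)c(C=O)c(Oc2c(C=O)c(C(=O)OC)c(OC)c(C=O)c2OC)c1C(=O)OCc1ccccc1 | intermediate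
21 | 2-[2,5-diformyl-4,6-dihydroxy-3-(methoxycarbonyl)phenoxy]-3-formyl-4-hydroxy-6-methylbenzoic acid | Cc1cc(O)c(C=O)c(Oc2c(C=O)c(C(=O)OC)c(O)c(C=O)c2O)c1C(=O)O | intermediate
22 | methyl 4,6,9-triformyl-3,8-dihydroxy-1-methyl-11-oxo-11H-dibenzo[b,e][1,4]dioxepine-7-carboxylate | Cc1cc(O)c(C=O)c2c1C(=O)Oc1c(C=O)c(O)c(C(=O)OC)c(C=O)c1O2 | intermediate
23 | racemic 1,4,10-trihydroxy-8-methyl-3,7-dioxo-1,3-dihydro-7H-isobenzofuro[4,5-b][1,4]benzodioxepine-5,11-dicarbaldehyde | Cc1cc(O)c(C=O)c2c1C(=O)Oc1c(C=O)c(O)c3c(c1O2)C(O)OC3=O | intermediate
24 | (1S)-1,4,10-trihydroxy-8-methyl-3,7-dioxo-1,3-dihydro-7H-isobenzofuro[4,5-b][1,4]benzodioxepine-5,11-dicarbaldehyde | Cc1cc(O)c(C=O)c2c1C(=O)Oc1c(C=O)c(O)c3c(c1O2)[C@@H](O)OC3=O | target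

Total step count: 14. Longest linear sequence: 10 (steps 1 to 5, then 10 to 14). Ring B takes 4 steps (6 to 9).

Steps most likely to fail

**Step 3.**
- What may go wrong: the aryllithiums present may compete with MeLi for the aryne (aryl–aryl coupling). LiCl loss may lag behind the quench. MeLi may over-add to the freshly formed carboxylate.
- Fallback: the two C–C bonds are made one after the other without an aryne.
- Setting out from 5, lithiation with s-BuLi in THF at −90 °C is followed at once by CO2, below the temperature of LiCl loss. This gives 6-chloro-3-(dimethoxymethyl)-2,4-dimethoxybenzoic acid F1.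
- The acidic work-up hydrolyses F1 to 6-chloro-3-formyl-2,4-dimethoxybenzoic acid F2.
- BnBr and KHCO3 in DMF give benzyl 6-chloro-3-formyl-2,4-dimethoxybenzoate F3.
- Suzuki–Miyaura methylation of the aryl chloride (trimethylboroxine, Pd(OAc)2, SPhos, K3PO4, dioxane, 100 °C) gives benzyl 3-formyl-2,4-dimethoxy-6-methylbenzoate F4.
- BCl3 (2.5 equiv, CH2Cl2, −78 to −10 °C) then removes the benzyl ester and the methyl ether lying between the two carbonyl groups. The route is rejoined at 13.

**Step 10.**
- What may go wrong: C–O bond formation may be sluggish because both partners are di-ortho-substituted. The phenoxide is also delocalised into two carbonyl groups and can sequester copper. Protodebromination, benzyl transfer and formyl-assisted ester hydrolysis could then overtake the coupling.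
- Fallback: a metal-free SNAr with nitrite as the leaving group, setting out from 15.
- Nitration (HNO3, 1 equiv, AcOH, 0 °C) at the only free position gives methyl 4,6-dihydroxy-2,5-dimethyl-3-nitrobenzoate F5.
- MeI and K2CO3 in DMF give methyl 4,6-dimethoxy-2,5-dimethyl-3-nitrobenzoate F6.
- NBS and AIBN in PhCF3 give methyl 2,5-bis(dibromomethyl)-4,6-dimethoxy-3-nitrobenzoate F7.
- AgNO3 in aqueous acetone gives methyl 2,5-diformyl-4,6-dimethoxy-3-nitrobenzoate F8.
- The nitro group of F8 is squeezed out of conjugation between formyl and methoxy and is activated by the ortho formyl group. Phenol 14 should displace it (K2CO3, DMF, 70 °C), and the route is rejoined at 20.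

**Step 14.**
- What may go wrong: racemisation on the column or during evaporation, or too little separation and solubility for preparative work.
- Fallback: a classical resolution through configurationally locked diastereomers, with release at a bond remote from the stereocentre.
- Setting out from 23, acid-catalysed pseudo-ester formation is run with (R)-1-phenylethanol (PPTS, toluene, 4 Å MS, 60 °C). It gives two diastereomers: the (1S)-1-[(1R)-1-phenylethoxy] derivative of the target F9 and the (1R)-1-[(1R)-1-phenylethoxy] epimer F10.
- They are separated on silica or by crystallisation. The unwanted epimer is re-equilibrated under the same acid.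
- Neutral hydrogenolysis of the wanted diastereomer (H2, 1 atm, Pd/C, EtOAc, 0 °C, closely monitored) cleaves the O–CH(CH3)Ph bond and leaves both C–O bonds of the acetal carbon untouched. Configuration is retained and the route is rejoined at 24.

Further compounds
F1 | step 3 | 6-chloro-3-(dimethoxymethyl)-2,4-dimethoxybenzoic acid | COC(OC)c1c(OC)cc(Cl)c(C(=O)O)c1OC
F2 | step 3 | 6-chloro-3-formyl-2,4-dimethoxybenzoic acid | O=Cc1c(OC)cc(Cl)c(C(=O)O)c1OC
F3 | step 3 | benzyl 6-chloro-3-formyl-2,4-dimethoxybenzoate | O=Cc1c(OC)cc(Cl)c(C(=O)OCc2ccccc2)c1OC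
F4 | step 3 | benzyl 3-formyl-2,4-dimethoxy-6-methylbenzoate | O=Cc1c(OC)cc(C)c(C(=O)OCc2ccccc2)c1OC
F5 | step 10 | methyl 4,6-dihydroxy-2,5-dimethyl-3-nitrobenzoate | COC(=O)c1c(C)c([N+](=O)[O-])c(O)c(C)c1O
F6 | step 10 | methyl 4,6-dimethoxy-2,5-dimethyl-3-nitrobenzoate | COC(=O)c1c(C)c([N+](=O)[O-])c(OC)c(C)c1OC
F7 | step 10 | methyl 2,5-bis(dibromomethyl)-4,6-dimethoxy-3-nitrobenzoate | COC(=O)c1c(C(Br)Br)c([N+](=O)[O-])c(OC)c(C(Br)Br)c1OC
F8 | step 10 | methyl 2,5-diformyl-4,6-dimethoxy-3-nitrobenzoate | COC(=O)c1c(C=O)c([N+](=O)[O-])c(OC)c(C=O)c1OC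
F9 | step 14 | (1S)-1-[(1R)-1-phenylethoxy] derivative of the target | Cc1cc(O)c(C=O)c2c1C(=O)Oc1c(C=O)c(O)c3c(c1O2)[C@@H](O[C@H](C)c4ccccc4)OC3=O
F10 | step 14 | (1R)-1-[(1R)-1-phenylethoxy] epimer | Cc1cc(O)c(C=O)c2c1C(=O)Oc1c(C=O)c(O)c3c(c1O2)[C@H](O[C@H](C)c4ccccc4)OC3=O
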